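**Retrosynthetic overview**
1. The target is reached by one global hydrogenolysis of an octa-O-benzyl, dibromo-capped chalcane–flavan dimer. This removes eight O-benzyl groups and two C–Br bonds.
2. The dimer is cut at the C1'–C8 bond. The nucleophile is tetra-O-benzylcatechin and the electrophile is a ring-opened catechin triacetate. The bond forms by anti attack on a trans-acetoxonium ion.
3. Key disconnection: the benzylic C–O bond of the triacetate. Ring C of a 6,8-dibromo-capped catechin is cut at C2–O1 by Ac2O, and C2 is re-bonded to oxygen by double inversion while O1 is capped as an acetate.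
4. Both halves come from (+)-catechin, which supplies all four stereocentres. The diarylmethine centre is the old C2, carried through two pairs of inversions.
5. Ring order: no permanent ring is built, since all aryl rings and the lower pyran are bought with catechin. The upper pyran is opened in step 3, and only a transient dioxolanylium ring forms, in steps 3 and 4.

Assumption: flavan numbering (O1, C2, C3, C4, C8; rings A, B, C) is used for the closed half. In the opened half the old C2, C3, C4 become C1', C2', C3', and the old rings A and B become rings D and E. The target is read as (2R,3S) in the flavan half and (1'S,2'S) in the chalcane half.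

**Step 1**
Reactants: 1 (+)-catechin; 2 benzyl bromide
Product: 3 (2R,3S)-5,7-bis(benzyloxy)-2-[3,4-bis(benzyloxy)phenyl]chroman-3-ol
Conditions: BnBr (4.4 equiv), K2CO3 (5 equiv), DMF, Ar, 0 °C to rt
Reagents that add atoms: benzyl bromide, BrCc1ccccc1
Why: Williamson etherification alkylates the four phenols under carbonate conditions that leave the much less acidic secondary 3-OH free, and no stereocentre is touched.

**Step 2**
Reactants: 3 tetra-O-benzylcatechin; 4 N-bromosuccinimide
Product: 5 (2R,3S)-5,7-bis(benzyloxy)-2-[3,4-bis(benzyloxy)phenyl]-6,8-dibromochroman-3-ol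
Conditions: NBS (2.1 equiv), CH2Cl2, −40 °C to 0 °C
Reagents that add atoms: N-bromosuccinimide, O=C1CCC(=O)N1Br
Why: In this electrophilic aromatic bromination ring A (a phloroglucinol triether) is far more activated than ring B, so two equivalents fill C8 and then C6, and the bromines block self-alkylation and C-acetylation later and leave in the last step.

**Step 3** (key step)
Reactants: 5 6,8-dibromo-tetra-O-benzylcatechin; 6 acetic anhydride
Product: 9 (1R,2S)-3-[2-acetoxy-4,6-bis(benzyloxy)-3,5-dibromophenyl]-1-[3,4-bis(benzyloxy)phenyl]propane-1,2-diyl diacetate, via 3-O-acetate 7 (not isolated), via acetoxonium acetate 8 (not isolated)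
Conditions: Ac2O (10 equiv), Sc(OTf)3 (5 mol %), CH2Cl2, 0 °C to rt
Reagents that add atoms: acetic anhydride, CC(=O)OC(C)=O
Why: Proposed new method: Lewis-acid-catalysed acylative scission of the flavan C2–O1 ether with anchimeric assistance; after fast O-acetylation to 7 the equatorial 3-acetoxy group lies antiperiplanar to C2–O1, so its carbonyl oxygen displaces the Sc-bound aryloxide from the rear (first inversion, new benzylic C–O bond, trans-dioxolanylium 8, the microscopic reverse of the orthoester-type closure used to build flavan-3-ols); the freed phenol is acetylated irreversibly, which pulls the otherwise unfavourable ring-opening equilibrium; acetate then opens 8 at the 3,4-dialkoxybenzylic carbon as in a Prévost reaction (second inversion) to give the (1R,2S)-erythro triacetate; plain benzyl ethers survive because they lack both the dialkoxybenzylic cation stabilisation and the participating group; the closest known reaction types are acylative ether cleavage with Ac2O and a Lewis acid, acetolysis of anhydrosugars and acyloxy participation in glycosylation, none of which has been shown on a flavan pyran ring.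

**Step 4**
Reactants: 9 ring-opened triacetate; 3 tetra-O-benzylcatechin
Product: 11 (2R,3S)-5,7-bis(benzyloxy)-2-[3,4-bis(benzyloxy)phenyl]-8-{(1S,2S)-3-[4,6-bis(benzyloxy)-3,5-dibromo-2-hydroxyphenyl]-1-[3,4-bis(benzyloxy)phenyl]-2-hydroxypropyl}chroman-3-ol, via coupled diacetate 10 (not isolated)
Conditions: 3 (3 equiv), TMSOTf (0.3 equiv), 4 Å MS, CH2Cl2, −78 to −40 °C; Et3N quench; then K2CO3, MeOH/THF, rt
Reagents that add atoms: none
Why: This is a Friedel–Crafts benzylation at C8 of ring A as in procyanidin couplings, in which TMSOTf ionises the benzylic acetate, the vicinal acetate re-forms the trans-acetoxonium (inversion) and C8 of 3 attacks anti to it (inversion), so the aryl group sits where O1 sat (the label changes from R to S only through CIP priorities), the fully substituted ring D cannot self-condense, and base-catalysed Zemplén-type methanolysis then removes both acetates.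

**Step 5**
Reactants: 11 octa-O-benzyl dibromo dimer
Product: 12 (2R,3S)-2-(3,4-dihydroxyphenyl)-8-[(1S,2S)-1-(3,4-dihydroxyphenyl)-2-hydroxy-3-(2,4,6-trihydroxyphenyl)propyl]chromane-3,5,7-triol
Conditions: H2 (1 atm), Pd(OH)2/C, NaOAc (2.5 equiv), THF/MeOH/H2O, rt
Reagents that add atoms: none
Why: Catalytic hydrogenolysis cleaves the eight benzyl ethers and hydrodehalogenates both aryl bromides in one operation, while NaOAc buffers the HBr so the acid-labile chalcane–flavan skeleton and its four stereocentres stay untouched.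

**Compound list**
1 | (+)-catechin, (2R,3S)-2-(3,4-dihydroxyphenyl)chromane-3,5,7-triol | Oc1cc(O)c2c(c1)O[C@H](c1ccc(O)c(O)c1)[C@@H](O)C2 | starting material
2 | benzyl bromide | BrCc1ccccc1 | starting material
3 | (2R,3S)-5,7-bis(benzyloxy)-2-[3,4-bis(benzyloxy)phenyl]chroman-3-ol | c1ccccc1COc1cc(OCc2ccccc2)c2c(c1)O[C@H](c1ccc(OCc3ccccc3)c(OCc3ccccc3)c1)[C@@H](O)C2 | intermediate
4 | N-bromosuccinimide | O=C1CCC(=O)N1Br | starting material
5 | (2R,3S)-5,7-bis(benzyloxy)-2-[3,4-bis(benzyloxy)phenyl]-6,8-dibromochroman-3-ol | c1ccccc1COc1c(Br)c(OCc2ccccc2)c2c(c1Br)O[C@H](c1ccc(OCc3ccccc3)c(OCc3ccccc3)c1)[C@@H](O)C2 | intermediate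
6 | acetic anhydride | CC(=O)OC(C)=O | starting material
7 | (2R,3S)-5,7-bis(benzyloxy)-2-[3,4-bis(benzyloxy)phenyl]-6,8-dibromochroman-3-yl acetate | c1ccccc1COc1c(Br)c(OCc2ccccc2)c2c(c1Br)O[C@H](c1ccc(OCc3ccccc3)c(OCc3ccccc3)c1)[C@@H](OC(C)=O)C2 | intermediate
8 | trans-(4S,5S)-5-[2-acetoxy-4,6-bis(benzyloxy)-3,5-dibromobenzyl]-4-[3,4-bis(benzyloxy)phenyl]-2-methyl-1,3-dioxolan-2-ylium acetate | CC1=[O+][C@@H](c2ccc(OCc3ccccc3)c(OCc3ccccc3)c2)[C@H](Cc2c(OC(C)=O)c(Br)c(OCc3ccccc3)c(Br)c2OCc2ccccc2)O1.CC([O-])=O | intermediate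
9 | (1R,2S)-3-[2-acetoxy-4,6-bis(benzyloxy)-3,5-dibromophenyl]-1-[3,4-bis(benzyloxy)phenyl]propane-1,2-diyl diacetate | CC(=O)Oc1c(Br)c(OCc2ccccc2)c(Br)c(OCc2ccccc2)c1C[C@H](OC(C)=O)[C@H](OC(C)=O)c1ccc(OCc2ccccc2)c(OCc2ccccc2)c1 | intermediate
10 | (1S,2S)-configured coupled diacetate: compound 11 bearing acetyl on the ring D phenol oxygen and on the C2' oxygen | CC(=O)Oc1c(Br)c(OCc2ccccc2)c(Br)c(OCc2ccccc2)c1C[C@H](OC(C)=O)[C@@H](c1ccc(OCc2ccccc2)c(OCc2ccccc2)c1)c1c(OCc2ccccc2)cc(OCc2ccccc2)c2c1O[C@H](c1ccc(OCc3ccccc3)c(OCc3ccccc3)c1)[C@@H](O)C2 | intermediate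
11 | (2R,3S)-5,7-bis(benzyloxy)-2-[3,4-bis(benzyloxy)phenyl]-8-{(1S,2S)-3-[4,6-bis(benzyloxy)-3,5-dibromo-2-hydroxyphenyl]-1-[3,4-bis(benzyloxy)phenyl]-2-hydroxypropyl}chroman-3-ol | Oc1c(Br)c(OCc2ccccc2)c(Br)c(OCc2ccccc2)c1C[C@H](O)[C@@H](c1ccc(OCc2ccccc2)c(OCc2ccccc2)c1)c1c(OCc2ccccc2)cc(OCc2ccccc2)c2c1O[C@H](c1ccc(OCc3ccccc3)c(OCc3ccccc3)c1)[C@@H](O)C2 | intermediate
12 | CNP0175733.2, (2R,3S)-2-(3,4-dihydroxyphenyl)-8-[(1S,2S)-1-(3,4-dihydroxyphenyl)-2-hydroxy-3-(2,4,6-trihydroxyphenyl)propyl]chromane-3,5,7-triol | Oc1cc(O)c(C[C@H](O)[C@@H](c2ccc(O)c(O)c2)c2c(O)cc(O)c3c2O[C@H](c2ccc(O)c(O)c2)[C@@H](O)C3)c(O)c1 | target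

**Totals**
Total step count: 5.
Longest linear sequence: 5 (1 → 3 → 5 → 9 → 11 → 12). Compound 3 is used twice.

**Steps most likely to fail**

Step 3 (the new step). The reaction may stop at 7. The benzylic cation may lose a proton to give an enol acetate. Some benzyl/acetyl exchange on the crowded ring may also occur, although this is harmless to the end product.

The fallback uses known chemistry, sets out from 1 and comes back at 12. Unprotected 1 is heated in dilute aqueous acid under N2. This is the long-known acid-catalysed self-condensation of catechin, in which ring C opens at C2–O1 and ring A of a second catechin captures the benzylic cation to give chalcane–flavan dimers. Compound 12 is separated from its C6-linked and C1'-epimeric isomers on Sephadex LH-20 and by reversed-phase HPLC. This is one step but has low yield and no selectivity. New compounds on its way: none F0.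

Step 4. If the free dialkoxybenzylic cation outruns the acetoxonium, facial selectivity drops. C6 attack or O-alkylation of the 3-OH of 3 may also compete.

The fallback replaces the intermolecular coupling with a tethered one. It sets out from 3 and 5 and comes back at 11.
- Compound 3 is opened onto glutaric anhydride (DMAP, pyridine) to give the hemiglutarate F1.
- F1 is esterified with the 3-OH of 5 (EDC, DMAP) to give the mixed glutarate diester F2.
- TMSOTf in CH2Cl2 at high dilution lets the glutarate carbonyl on the dibromo half open ring C by the same participation mode. Re-closure by the free phenol only regenerates F2.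
- The tethered C8 then closes the 14-membered macrolactone F3. This is the diester-linker tactic known from procyanidin couplings.
- K2CO3 in MeOH removes the tether and gives 11.

Step 5. HBr release, catalyst poisoning by bromide or incomplete debromination may damage or contaminate the sensitive polyphenol.

The fallback separates the two events. It sets out from 11 and comes back at 12. Halogen–lithium exchange (n-BuLi, 6 equiv, THF, −78 °C, MeOH quench) gives the debrominated octabenzyl ether F4. F4 is then debenzylated under neutral conditions (H2, Pd(OH)2/C, THF/MeOH) with no acid formed, which gives 12.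

**Further compounds**
F0 | step 3 | none | none
F1 | step 4 | hemiglutarate, 5-{[(2R,3S)-5,7-bis(benzyloxy)-2-[3,4-bis(benzyloxy)phenyl]chroman-3-yl]oxy}-5-oxopentanoic acid | c1ccccc1COc1cc(OCc2ccccc2)c2c(c1)O[C@H](c1ccc(OCc3ccccc3)c(OCc3ccccc3)c1)[C@@H](OC(=O)CCCC(O)=O)C2
F2 | step 4 | mixed glutarate diester joining the 3-oxygen of 3 to the 3-oxygen of 5 | c1ccccc1COc1cc(OCc2ccccc2)c2c(c1)O[C@H](c1ccc(OCc3ccccc3)c(OCc3ccccc3)c1)[C@@H](OC(=O)CCCC(=O)O[C@H]1Cc3c(OCc4ccccc4)c(Br)c(OCc4ccccc4)c(Br)c3O[C@@H]1c1ccc(OCc3ccccc3)c(OCc3ccccc3)c1)C2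
F3 | step 4 | 14-membered macrolactone: compound 11 with its C2' oxygen and C3 oxygen bridged by a glutaryl unit, ring D phenol free | Oc1c(Br)c(OCc2ccccc2)c(Br)c(OCc2ccccc2)c1C[C@@H]1OC(=O)CCCC(=O)O[C@H]2Cc3c(OCc4ccccc4)cc(OCc4ccccc4)c([C@@H]1c1ccc(OCc4ccccc4)c(OCc4ccccc4)c1)c3O[C@@H]2c1ccc(OCc2ccccc2)c(OCc2ccccc2)c1
F4 | step 5 | debrominated octabenzyl ether: compound 11 with hydrogen in place of both bromines | Oc1cc(OCc2ccccc2)cc(OCc2ccccc2)c1C[C@H](O)[C@@H](c1ccc(OCc2ccccc2)c(OCc2ccccc2)c1)c1c(OCc2ccccc2)cc(OCc2ccccc2)c2c1O[C@H](c1ccc(OCc3ccccc3)c(OCc3ccccc3)c1)[C@@H](O)C2
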